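The numbers in the tables were computed on assumed constants, and the scatter is random.

The 1.20 M of partner in the flask is the amount to follow: the two steps that make product use it, and the protic impurity takes it as well.

| setting | north-east | east | flask |
|---|---|---|---|
| left-handed substrate | 1 M | 1 M | 1.0 M |
| right-handed substrate | 1 M | 1 M | 1.0 M |
| partner | 1.2 M | 1.2 M | 1.20 M |
| protic impurity | 0.10 M | 0.050 M | 0.100 M |
| free catalyst | 30 mM | 30 mM | 30 mM |
| remark | the very flask that is asked about, followed so far | run made earlier |  |

- north-east (time / h: left-handed product / %): 0.833: 16; 2.00: 25; 4.00: 36; 10.0: 40
- east (time / h: left-handed product / %): 2.00: 26; 5.00: 36; 10.0: 37; 25.0: 47

(each reading ± 2 percentage points)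

- apparent order in partner when 30% of the left-handed substrate and right-handed substrate together are converted (percent change of the rate of making left-handed product for one percent more partner charged)
- apparent order in free catalyst when 30% of the left-handed substrate and right-handed substrate together are converted (percent change of the rate of making left-handed product for one percent more free catalyst charged)

- free catalyst is single-handed; left-handed substrate and right-handed substrate are mirror images of each other, charged as a racemate, each of them at the stated concentration
- the analysis behind the earlier runs scatters by 2 percentage points, standard deviation
- steps thought possible: partner + free catalyst + left-handed substrate -> free catalyst + left-handed product; partner + free catalyst + right-handed substrate -> free catalyst + right-handed product; partner + protic impurity -> quenched reagent; 2 free catalyst -> spent catalyst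
- no earlier run changes the charge of free catalyst; that part of a forecast is a guess
- no earlier run changes the charge of partner; that part of a forecast is a guess

When 30% of the two substrates together are converted, 0.600 M of partner has gone into product, whichever substrate reacted. Counting the whole 0.100 M of protic impurity as quenched reagent, the reckoning made here leaves 0.500 M of partner in the flask.

Two amounts now matter: the partner charged and the partner remaining at that conversion. At fixed conversion, and with the whole protic impurity counted as quenched reagent, a larger charge leaves the amount used unchanged in this reckoning, so the whole addition lands on a remainder smaller than the charge. The proposed steps that make product hold [partner] to the first power; with free catalyst and substrate taken as unchanged at that conversion, the apparent order in partner is estimated here as the leverage of the charge, the partner charged over the partner remaining at the moment looked at, here 2.40.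

The forecast gives 2.8 for partner, from 2 to 3.6, and 1.05 for free catalyst, from 0.9 to 1.3. Its partner figure stands above the leverage, and it gives this ground: “Reaching that point sooner preserves more catalyst”.

The flask gives 2.5 in partner and 1.1 in free catalyst.

    partner + free catalyst + left-handed substrate → free catalyst + left-handed product (k = 15.0 M⁻² h⁻¹)
    partner + free catalyst + right-handed substrate → free catalyst + right-handed product (k = 0.860 M⁻² h⁻¹)
    partner + protic impurity → quenched reagent (k = 0.850 M⁻¹ h⁻¹)
    2 free catalyst → spent catalyst (k = 0.750 M⁻¹ h⁻¹)

That conversion comes at 2.47 h. At 2.50 h, just after that moment, partner stands at 43.1% of its charge, which puts the leverage taken from the flask's own state at 2.32. In the east run, with 0.050 M of protic impurity, the same reckoning leaves 0.550 M of partner, so the leverage there is lower than in the flask, at 2.18.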